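**Retrosynthetic overview**

- The γ-lactone (O6–C12) is closed last, by desilylation of a seco diester that already carries the epoxyangelate on O8.
- Key disconnection: the C7–C8 bond of the ten-membered carbocycle C1–C10. The C6(O)/C7/C8(O) triad (6,7-anti; 7,8-syn, H7 and H8 cis) is the syn adduct of a (Z)-2-(bromomethyl)enoate, so C8, not the lactone carbinol C6, is made the aldehyde, and the C6 silyl ether is the controlling centre.
- The open chain comes from (S)-glyceraldehyde acetonide (C5–C7, stereocentre C6), a Still–Gennari olefination (Z-C4=C5), an asymmetric vinylogous Mukaiyama aldol (C2–C3, C3 and E-C1=C10) and a vinylalumination/SN2′ bromination (C11–C13).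
- Ring order: carbocycle (chromium allylation), then lactone. The (2R,3R)-epoxy acid comes from angelyl alcohol by Sharpless epoxidation.

Key step: step 16

Remark: locants C1–C15 are the germacrane locants of the target (C12 lactone carbonyl, C13 exo-methylene, C14 ester carbon, C15 methyl); TBS = tert-butyldimethylsilyl, TES = triethylsilyl, PMB = 4-methoxybenzyl; (S)-glyceraldehyde acetonide, the PMB bromoethyl ether and methyl angelate are assumed to be catalogue compounds, and the D-tryptophan-derived catalyst of step 7 is assumed to shield the Re face of the enal.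

**Route**

Step 1
Reactants: 1 trimethyl phosphonoacetate; 2 1-[(2-bromoethoxy)methyl]-4-methoxybenzene
Product: 3 methyl 2-(dimethoxyphosphoryl)-4-(PMBO)butanoate (racemic)
Conditions: NaH, DMF, 0 °C; then 2, NaI (cat.), 60 °C
Reagents that add atoms: none
Why: C-alkylation of the phosphonoacetate anion by a primary bromide (malonate-type alkylation) should give 3; its stereocentre becomes sp2 in step 2.

Step 2
Reactants: 3 methyl 2-(dimethoxyphosphoryl)-4-(PMBO)butanoate; 4 acetaldehyde
Product: 5 methyl (2E)-2-[2-(PMBO)ethyl]but-2-enoate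
Conditions: NaH, THF, 0 °C; then 4, 0 → 25 °C
Reagents that add atoms: none
Why: Horner–Wadsworth–Emmons olefination should give mainly the E enoate, and any Z isomer converges to the same dienolate in step 3.

Step 3
Reactants: 5 methyl (2E)-2-[2-(PMBO)ethyl]but-2-enoate
Product: 6 vinylketene silyl acetal, tert-butyl{[(1Z)-1-methoxy-2-[2-(PMBO)ethyl]buta-1,3-dien-1-yl]oxy}dimethylsilane
Conditions: LDA, THF/DMPU, −78 °C; TBSCl, −78 → 0 °C
Reagents that add atoms: tert-butyldimethylsilyl chloride, CC(C)(C)[Si](C)(C)Cl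
Why: γ-Deprotonation of the tiglate-type ester and O-silylation is the standard entry to α-substituted vinylketene silyl acetals; the acetal geometry is of no consequence.

Step 4
Reactants: 7 (S)-2,2-dimethyl-1,3-dioxolane-4-carbaldehyde; 8 ethyl 2-[bis(2,2,2-trifluoroethoxy)phosphoryl]propanoate
Product: 9 ethyl (2Z)-3-[(4R)-2,2-dimethyl-1,3-dioxolan-4-yl]-2-methylprop-2-enoate
Conditions: KHMDS, 18-crown-6, THF, −78 °C
Reagents that add atoms: none
Why: Still–Gennari olefination should give the Z trisubstituted enoate (C3 cis to C6 across C4=C5); the C6 stereocentre is carried over from 7 untouched.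

Step 5
Reactants: 9 ethyl (2Z)-3-[(4R)-2,2-dimethyl-1,3-dioxolan-4-yl]-2-methylprop-2-enoate
Product: 10 (2Z)-3-[(4R)-2,2-dimethyl-1,3-dioxolan-4-yl]-2-methylprop-2-en-1-ol
Conditions: DIBAL-H (2.2 equiv), CH2Cl2, −78 °C; Rochelle salt
Reagents that add atoms: none
Why: 1,2-Reduction of the enoate by DIBAL-H leaves the Z olefin and the acetal intact.

Step 6
Reactants: 10 (2Z)-3-[(4R)-2,2-dimethyl-1,3-dioxolan-4-yl]-2-methylprop-2-en-1-ol
Product: 11 (2Z)-3-[(4R)-2,2-dimethyl-1,3-dioxolan-4-yl]-2-methylprop-2-enal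
Conditions: MnO2, CH2Cl2, 25 °C; used at once
Reagents that add atoms: none
Why: Neutral allylic oxidation with MnO2 should keep the Z geometry of the enal.

Step 7
Reactants: 11 (2Z)-3-[(4R)-2,2-dimethyl-1,3-dioxolan-4-yl]-2-methylprop-2-enal; 6 vinylketene silyl acetal
Product: 12 methyl (2E,5S,6Z)-7-[(4R)-2,2-dimethyl-1,3-dioxolan-4-yl]-5-hydroxy-2-[2-(PMBO)ethyl]-6-methylhepta-2,6-dienoate
Conditions: B-phenyl oxazaborolidinone of N-tosyl-D-tryptophan (20 mol %), i-PrOH, EtCN, −78 °C
Reagents that add atoms: none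
Why: Catalytic asymmetric vinylogous Mukaiyama aldol: the α-substituted dienolate reacts at its γ-carbon (C2) and gives the E-C1=C10 enoate, and the catalyst should direct attack to the Si face of the aldehyde so that C3 becomes S (sense to be confirmed by Mosher analysis).

Step 8
Reactants: 12 methyl (2E,5S,6Z)-7-[(4R)-2,2-dimethyl-1,3-dioxolan-4-yl]-5-hydroxy-2-[2-(PMBO)ethyl]-6-methylhepta-2,6-dienoate
Product: 13 the 5-O-TBS ether of 12
Conditions: TBSOTf, 2,6-lutidine, CH2Cl2, −78 °C
Reagents that add atoms: tert-butyldimethylsilyl triflate, CC(C)(C)[Si](C)(C)OS(=O)(=O)C(F)(F)F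
Why: Silylation of the secondary allylic alcohol under buffered conditions protects O3 until the last step.

Step 9
Reactants: 13 the 5-O-TBS ether of 12
Product: 14 methyl (2E,5S,6Z,8R)-5-(TBSO)-8,9-dihydroxy-2-[2-(PMBO)ethyl]-6-methylnona-2,6-dienoate
Conditions: CuCl2·2H2O, MeCN, 0 °C
Reagents that add atoms: none
Why: Mild Lewis acid hydrolysis of a terminal isopropylidene acetal should spare the TBS and PMB ethers and frees O6 and O7-CH2.

Step 10
Reactants: 14 methyl (2E,5S,6Z,8R)-5-(TBSO)-8,9-dihydroxy-2-[2-(PMBO)ethyl]-6-methylnona-2,6-dienoate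
Product: 15 the 8,9-bis-O-TES ether of 14
Conditions: TESCl, imidazole, DMAP (cat.), CH2Cl2, 0 → 25 °C
Reagents that add atoms: chlorotriethylsilane, CC[Si](Cl)(CC)CC
Why: Exhaustive silylation sets up the selective oxidation of the primary TES ether and leaves O6 protected.

Step 11
Reactants: 15 the 8,9-bis-O-TES ether of 14
Product: 16 methyl (2E,5S,6Z,8R)-5-(TBSO)-2-[2-(PMBO)ethyl]-6-methyl-9-oxo-8-(TESO)nona-2,6-dienoate
Conditions: (COCl)2, DMSO, CH2Cl2, −78 → −40 °C; Et3N, −78 → −20 °C; used crude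
Reagents that add atoms: none
Why: Swern conditions cleave and oxidise a primary TES ether directly while secondary silyl ethers stay; the α-silyloxy β,γ-unsaturated aldehyde (C7) is used at once to avoid epimerisation at C6.

Step 12
Reactants: 16 methyl (2E,5S,6Z,8R)-5-(TBSO)-2-[2-(PMBO)ethyl]-6-methyl-9-oxo-8-(TESO)nona-2,6-dienoate; 17 methyl propiolate
Product: 19 dimethyl (2E,5S,6Z,8R,9RS)-5-(TBSO)-9-hydroxy-2-[2-(PMBO)ethyl]-6-methyl-10-methylidene-8-(TESO)undeca-2,6-dienedioate, via vinylalane 18 (not isolated)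
Conditions: 17, DIBAL-H, NMO, THF, 0 °C; then 16, 0 → 25 °C; Rochelle salt
Reagents that add atoms: none
Why: Vinylalumination (hydroalumination of the propiolate, then 1,2-addition of the α-aluminoacrylate) gives the Baylis–Hillman-type adduct without amine base; the C7 carbinol forms as an epimer mixture that is erased in step 13.

Step 13
Reactants: 19 dimethyl (2E,5S,6Z,8R,9RS)-5-(TBSO)-9-hydroxy-2-[2-(PMBO)ethyl]-6-methyl-10-methylidene-8-(TESO)undeca-2,6-dienedioate
Product: 20 dimethyl (2E,5S,6Z,8R,9Z)-10-(bromomethyl)-5-(TBSO)-2-[2-(PMBO)ethyl]-6-methyl-8-(TESO)undeca-2,6,9-trienedioate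
Conditions: NBS, Me2S, CH2Cl2, 0 → 25 °C
Reagents that add atoms: N-bromosuccinimide, O=C1CCC(=O)N1Br
Why: SN2′ bromination of the Baylis–Hillman alcohol with the Corey–Kim reagent should give the thermodynamically preferred (Z)-2-(bromomethyl)enoate, with C6 cis to CH2Br.

Step 14
Reactants: 20 dimethyl (2E,5S,6Z,8R,9Z)-10-(bromomethyl)-5-(TBSO)-2-[2-(PMBO)ethyl]-6-methyl-8-(TESO)undeca-2,6,9-trienedioate
Product: 21 the 2-(2-hydroxyethyl) analogue of 20 (free C8 alcohol)
Conditions: DDQ, CH2Cl2/pH 7 buffer, 0 °C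
Reagents that add atoms: none
Why: Oxidative PMB cleavage under buffered conditions should leave the allylic bromide, the silyl ethers and the olefins untouched.

Step 15
Reactants: 21 the 2-(2-hydroxyethyl) analogue of 20
Product: 22 the 2-(2-oxoethyl) analogue of 20 (C8 aldehyde)
Conditions: Dess–Martin periodinane, NaHCO3, CH2Cl2, 0 °C; used crude
Reagents that add atoms: none
Why: Buffered Dess–Martin oxidation gives the β,γ-unsaturated aldehyde without base; it is used at once so that the C1=C10 olefin cannot move into conjugation.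

Step 16
Reactants: 22 the 2-(2-oxoethyl) analogue of 20
Product: 25 methyl (1E,4S,5Z,7R,8R,9R)-4-(TBSO)-9-hydroxy-8-(3-methoxy-3-oxoprop-1-en-2-yl)-5-methyl-7-(TESO)cyclodeca-1,5-diene-1-carboxylate (3S,6R,7R,8R in target locants), via allylchromium species 23 (not isolated), via trimethylsilyl ether 24 (not isolated)
Conditions: CrCl2 (6 equiv), TMSCl (3 equiv), THF, 25 °C, 22 added over 12 h (2 mM); then aq. citric acid, 0 °C
Reagents that add atoms: none
Why: Cr(II) inserts into the allylic C13–Br bond to give the σ-allylchromium(III) species 23, which adds through its γ-carbon C7 to the tethered C8 aldehyde in a six-membered chair (Zimmerman–Traxler) transition state, and TMSCl silylates the chromium alkoxide so that O8 cannot lactonise onto the C12 or C14 esters. The closest known reaction type is the Nozaki–Hiyama–Kishi/Barbier macrocyclisation of 2-(bromomethyl)acrylate aldehydes, which is known to close ten-membered carbocycles. The only ring closed is the carbocycle C1–C10, by intramolecular γ-allylation (C7–C8 bond) of a chain that is pre-bent by its two ring-cis olefins C1=C10 and C4=C5. C8 is set by simple diastereoselection: the 2-ester allylchromium keeps C6 cis to CH2Cr and the aldehyde chain (C9) sits equatorial, which gives the 7,8-syn adduct, the same preference that makes open-chain additions of such reagents cis-lactone selective. C7 is set by C6: allylic 1,3-strain holds H6 in the allyl plane next to C13, the tether carbon C5 must lie on the attacking face and the OTES group anti to it, which gives the 6,7-anti relation and so 6R,7R,8R. The step needs γ- over α-attack (inherent to allylchromium reagents) and ring closure over oligomerisation and over β-silyloxy elimination, which slow addition at high dilution and the preference of chromium for the primary allyl terminus should secure.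

Step 17
Reactants: 26 methyl angelate, methyl (2Z)-2-methylbut-2-enoate
Product: 27 (2Z)-2-methylbut-2-en-1-ol
Conditions: LiAlH4, Et2O, 0 °C
Reagents that add atoms: none
Why: Hydride reduction of the ester gives angelyl alcohol with the Z geometry kept.

Step 18
Reactants: 27 (2Z)-2-methylbut-2-en-1-ol
Product: 28 [(2S,3R)-2,3-dimethyloxiran-2-yl]methanol
Conditions: Ti(OiPr)4 (10 mol %), L-(+)-diethyl tartrate (12 mol %), t-BuOOH, 4 Å MS, CH2Cl2, −20 °C
Reagents that add atoms: tert-butyl hydroperoxide, CC(C)(C)OO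
Why: Sharpless asymmetric epoxidation with L-(+)-tartrate should deliver oxygen to the face that gives the (2S,3R)-epoxy alcohol, and the Z olefin fixes the cis relation of CH2OH and the C3 methyl.

Step 19
Reactants: 28 [(2S,3R)-2,3-dimethyloxiran-2-yl]methanol
Product: 29 (2R,3R)-2,3-dimethyloxirane-2-carboxylic acid
Conditions: RuCl3 (cat.), NaIO4, CCl4/MeCN/H2O, 25 °C
Reagents that add atoms: water, O
Why: RuO4 oxidation of the primary alcohol to the acid leaves the epoxide untouched; C2 becomes R only through the change in CIP priorities.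

Step 20
Reactants: 25 macrocyclic alcohol; 29 (2R,3R)-2,3-dimethyloxirane-2-carboxylic acid
Product: 31 the 9-O-[(2R,3R)-2,3-dimethyloxirane-2-carbonyl] ester of 25, via mixed anhydride 30 (not isolated)
Conditions: 29, 2,4,6-trichlorobenzoyl chloride, Et3N, THF, 25 °C; then 25, DMAP, toluene, 25 °C
Reagents that add atoms: none
Why: Yamaguchi esterification acylates O8 with retention at C8 and without touching the epoxide; it is run directly after step 16 so that the free 8-OH cannot lactonise onto the C12 or C14 ester.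

Step 21
Reactants: 31 the epoxyangelate of 25
Product: 33 CNP0143679.1, via seco hydroxy ester 32 (not isolated)
Conditions: HF·pyridine, pyridine, THF, 0 → 25 °C
Reagents that add atoms: none
Why: Buffered HF removes both silyl ethers, and the freed 6-OH should close the trans γ-lactone on the C12 methyl ester (5-exo-trig transesterification), while the E geometry of C1=C10 keeps 3-OH away from C14.

**Compound list**

1 | trimethyl phosphonoacetate | COC(=O)CP(=O)(OC)OC | starting material
2 | 1-[(2-bromoethoxy)methyl]-4-methoxybenzene | COc1ccc(COCCBr)cc1 | starting material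
3 | methyl 2-(dimethoxyphosphoryl)-4-(PMBO)butanoate (racemic) | COC(=O)C(CCOCc1ccc(OC)cc1)P(=O)(OC)OC | intermediate
4 | acetaldehyde | CC=O | starting material
5 | methyl (2E)-2-[2-(PMBO)ethyl]but-2-enoate | C/C=C(/C(=O)OC)CCOCc1ccc(OC)cc1 | intermediate
6 | vinylketene silyl acetal of 5 | CO/C(O[Si](C)(C)C(C)(C)C)=C(/C=C)CCOCc1ccc(OC)cc1 | intermediate
7 | (S)-2,2-dimethyl-1,3-dioxolane-4-carbaldehyde | O=C[C@@H]1COC(C)(C)O1 | starting material
8 | ethyl 2-[bis(2,2,2-trifluoroethoxy)phosphoryl]propanoate | CCOC(=O)C(C)P(=O)(OCC(F)(F)F)OCC(F)(F)F | starting material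
9 | ethyl (2Z)-3-[(4R)-2,2-dimethyl-1,3-dioxolan-4-yl]-2-methylprop-2-enoate | CCOC(=O)/C(C)=C\[C@@H]1COC(C)(C)O1 | intermediate
10 | (2Z)-3-[(4R)-2,2-dimethyl-1,3-dioxolan-4-yl]-2-methylprop-2-en-1-ol | OC/C(C)=C\[C@@H]1COC(C)(C)O1 | intermediate
11 | (2Z)-3-[(4R)-2,2-dimethyl-1,3-dioxolan-4-yl]-2-methylprop-2-enal | O=C/C(C)=C\[C@@H]1COC(C)(C)O1 | intermediate
12 | methyl (2E,5S,6Z)-7-[(4R)-2,2-dimethyl-1,3-dioxolan-4-yl]-5-hydroxy-2-[2-(PMBO)ethyl]-6-methylhepta-2,6-dienoate | CC1(C)OC[C@@H](/C=C(/C)[C@@H](O)C/C=C(/C(=O)OC)CCOCc2ccc(OC)cc2)O1 | intermediate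
13 | 5-O-TBS ether of 12 | CC1(C)OC[C@@H](/C=C(/C)[C@@H](O[Si](C)(C)C(C)(C)C)C/C=C(/C(=O)OC)CCOCc2ccc(OC)cc2)O1 | intermediate
14 | methyl (2E,5S,6Z,8R)-5-(TBSO)-8,9-dihydroxy-2-[2-(PMBO)ethyl]-6-methylnona-2,6-dienoate | OC[C@H](O)/C=C(/C)[C@@H](O[Si](C)(C)C(C)(C)C)C/C=C(/C(=O)OC)CCOCc1ccc(OC)cc1 | intermediate
15 | 8,9-bis-O-TES ether of 14 | CC[Si](CC)(CC)OC[C@H](O[Si](CC)(CC)CC)/C=C(/C)[C@@H](O[Si](C)(C)C(C)(C)C)C/C=C(/C(=O)OC)CCOCc1ccc(OC)cc1 | intermediate
16 | C7 aldehyde, methyl (2E,5S,6Z,8R)-5-(TBSO)-2-[2-(PMBO)ethyl]-6-methyl-9-oxo-8-(TESO)nona-2,6-dienoate | O=C[C@H](O[Si](CC)(CC)CC)/C=C(/C)[C@@H](O[Si](C)(C)C(C)(C)C)C/C=C(/C(=O)OC)CCOCc1ccc(OC)cc1 | intermediate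
17 | methyl propiolate | C#CC(=O)OC | starting material
18 | [1-(methoxycarbonyl)ethenyl]bis(2-methylpropyl)aluminium | C=C(C(=O)OC)[Al](CC(C)C)CC(C)C | intermediate
19 | Baylis–Hillman-type adduct (C7 carbinol epimers) | C=C(C(=O)OC)C(O)[C@H](O[Si](CC)(CC)CC)/C=C(/C)[C@@H](O[Si](C)(C)C(C)(C)C)C/C=C(/C(=O)OC)CCOCc1ccc(OC)cc1 | intermediate
20 | (Z)-allylic bromide with C8–OPMB | BrC/C(C(=O)OC)=C\[C@H](O[Si](CC)(CC)CC)/C=C(/C)[C@@H](O[Si](C)(C)C(C)(C)C)C/C=C(/C(=O)OC)CCOCc1ccc(OC)cc1 | intermediate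
21 | (Z)-allylic bromide with free C8 alcohol | BrC/C(C(=O)OC)=C\[C@H](O[Si](CC)(CC)CC)/C=C(/C)[C@@H](O[Si](C)(C)C(C)(C)C)C/C=C(/C(=O)OC)CCO | intermediate
22 | (Z)-allylic bromide C8 aldehyde | BrC/C(C(=O)OC)=C\[C@H](O[Si](CC)(CC)CC)/C=C(/C)[C@@H](O[Si](C)(C)C(C)(C)C)C/C=C(/C(=O)OC)CC=O | intermediate
23 | σ-allylchromium(III) dichloride of 22 (solvent ligands omitted) | Cl[Cr](Cl)C/C(C(=O)OC)=C\[C@H](O[Si](CC)(CC)CC)/C=C(/C)[C@@H](O[Si](C)(C)C(C)(C)C)C/C=C(/C(=O)OC)CC=O | intermediate
24 | 8-O-TMS ether of 25 | C=C(C(=O)OC)[C@H]1[C@H](O[Si](CC)(CC)CC)/C=C(/C)[C@@H](O[Si](C)(C)C(C)(C)C)C/C=C(/C(=O)OC)C[C@H]1O[Si](C)(C)C | intermediate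
25 | macrocyclic alcohol (3S,6R,7R,8R; 3-OTBS, 6-OTES, 8-OH) | C=C(C(=O)OC)[C@H]1[C@H](O[Si](CC)(CC)CC)/C=C(/C)[C@@H](O[Si](C)(C)C(C)(C)C)C/C=C(/C(=O)OC)C[C@H]1O | intermediate
26 | methyl angelate | C/C=C(/C)C(=O)OC | starting material
27 | (2Z)-2-methylbut-2-en-1-ol | C/C=C(/C)CO | intermediate
28 | [(2S,3R)-2,3-dimethyloxiran-2-yl]methanol | OC[C@]1(C)O[C@@H]1C | intermediate
29 | (2R,3R)-2,3-dimethyloxirane-2-carboxylic acid | OC(=O)[C@]1(C)O[C@@H]1C | intermediate
30 | mixed anhydride of 29 with 2,4,6-trichlorobenzoic acid | O=C(OC(=O)c1c(Cl)cc(Cl)cc1Cl)[C@]2(C)O[C@@H]2C | intermediate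
31 | 8-O-epoxyangelate of 25 | C=C(C(=O)OC)[C@H]1[C@H](O[Si](CC)(CC)CC)/C=C(/C)[C@@H](O[Si](C)(C)C(C)(C)C)C/C=C(/C(=O)OC)C[C@H]1OC(=O)[C@]2(C)O[C@@H]2C | intermediate
32 | seco hydroxy ester (3,6-diol of 31) | C=C(C(=O)OC)[C@H]1[C@H](O)/C=C(/C)[C@@H](O)C/C=C(/C(=O)OC)C[C@H]1OC(=O)[C@]2(C)O[C@@H]2C | intermediate
33 | CNP0143679.1 | C=C1C(=O)O[C@@H]2/C=C(/C)[C@@H](O)C/C=C(/C(=O)OC)C[C@@H](OC(=O)[C@]3(C)O[C@@H]3C)[C@@H]12 | target

**Step count and risks**

Total step count: 21. Longest linear sequence: 15 steps (steps 4–16, 20 and 21, from 7).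

Steps most likely to fail:

1. Step 16. The strained ten-membered closure may run through a boat-like or aldehyde-axial transition state, which would erode or invert the simple diastereoselection at C8. The allylchromium species may also oligomerise or lose the δ-silyloxy group before it closes. Fallback, from 19: PPTS in MeOH removes the 6-O-TES group and acid catalysis closes the hydroxy methylene lactone F1. NBS/Me2S (SN2′) then gives the bromomethyl butenolide F2, in which the allyl geometry is locked and the C6 substituent shields one face of C7. DDQ and Dess–Martin oxidation give the butenolide alcohol F3 and the butenolide aldehyde F4. CrCl2 closure of F4 must attack C7 anti to C5 (trans-lactone fixed by the five-membered ring) and, through the E-type chair, should give the 8-epi hydroxy lactone F5 (8S). Mitsunobu esterification of F5 with 29 (PPh3, DIAD) inverts C8 and gives the 3-O-TBS ether of the target F6. HF·pyridine then gives 33, where the fallback rejoins the route.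

2. Step 7. The catalyst may give insufficient facial control on the Z-enal, which already carries the C6 stereocentre, and α-attack of the hindered dienolate or Z-to-E drift of the enal may compete. Fallback, from 11: a Nagao acetate aldol with 3-acetyl-4-isopropyl-1,3-thiazolidine-2-thione (Sn(OTf)2, N-ethylpiperidine, −78 °C; the auxiliary enantiomer is chosen for 3S) gives the aldol adduct F7. TBSOTf gives its silyl ether F8, and DIBAL-H at −78 °C releases the β-silyloxy aldehyde F9. Horner–Wadsworth–Emmons reaction of F9 with phosphonate 3 (NaH, THF) gives 13, where the fallback rejoins the route.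

3. Step 20. Acyl transfer from a hindered acid to a hindered secondary alcohol is slow, so base-catalysed lactonisation of O8 onto the C12 (or C14) ester may overtake it. Fallback, from 25: the lactonisation is run on purpose (DBU cat., CH2Cl2) to the cis-8,12-lactone F10. PPTS/MeOH removes the 6-O-TES group, and equilibration with DBU should move the lactone to O6, the arrangement favoured in 8β-oxygenated germacranolides, to give the 8-hydroxy 6,12-lactone F11. Esterification of F11 with 29 under the step 20 conditions gives the 3-O-TBS ether of the target F6, and HF·pyridine gives 33.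

**Further compounds**

F1 | step 16 | 6,12-lactone of 19 with free C7-OH (epimers), 3-OTBS, C8-OPMB | C=C1C(O)[C@@H](/C=C(/C)[C@@H](O[Si](C)(C)C(C)(C)C)C/C=C(/C(=O)OC)CCOCc2ccc(OC)cc2)OC1=O
F2 | step 16 | 3-(bromomethyl)butenolide, C8-OPMB | BrCC1=C[C@@H](/C=C(/C)[C@@H](O[Si](C)(C)C(C)(C)C)C/C=C(/C(=O)OC)CCOCc2ccc(OC)cc2)OC1=O
F3 | step 16 | 3-(bromomethyl)butenolide, free C8 alcohol | BrCC1=C[C@@H](/C=C(/C)[C@@H](O[Si](C)(C)C(C)(C)C)C/C=C(/C(=O)OC)CCO)OC1=O
F4 | step 16 | 3-(bromomethyl)butenolide, C8 aldehyde | BrCC1=C[C@@H](/C=C(/C)[C@@H](O[Si](C)(C)C(C)(C)C)C/C=C(/C(=O)OC)CC=O)OC1=O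
F5 | step 16 | 8-epi (8S) hydroxy lactone, 3-OTBS | C=C1C(=O)O[C@@H]2/C=C(/C)[C@@H](O[Si](C)(C)C(C)(C)C)C/C=C(/C(=O)OC)C[C@H](O)[C@@H]12
F6 | step 16 | 3-O-TBS ether of 33 | C=C1C(=O)O[C@@H]2/C=C(/C)[C@@H](O[Si](C)(C)C(C)(C)C)C/C=C(/C(=O)OC)C[C@@H](OC(=O)[C@]3(C)O[C@@H]3C)[C@@H]12
F7 | step 7 | Nagao acetate aldol adduct of 11 (3S; hand of the auxiliary not drawn here or in F8) | CC(C)C1CSC(=S)N1C(=O)C[C@H](O)/C(C)=C\[C@@H]2COC(C)(C)O2
F8 | step 7 | TBS ether of F7 | CC(C)C1CSC(=S)N1C(=O)C[C@H](O[Si](C)(C)C(C)(C)C)/C(C)=C\[C@@H]2COC(C)(C)O2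
F9 | step 7 | (3S,4Z)-3-(TBSO)-5-[(4R)-2,2-dimethyl-1,3-dioxolan-4-yl]-4-methylpent-4-enal | O=CC[C@H](O[Si](C)(C)C(C)(C)C)/C(C)=C\[C@@H]1COC(C)(C)O1
F10 | step 20 | cis-8,12-lactone of 25 (3-OTBS, 6-OTES) | C=C1[C@H]2[C@H](O[Si](CC)(CC)CC)/C=C(/C)[C@@H](O[Si](C)(C)C(C)(C)C)C/C=C(/C(=O)OC)C[C@H]2OC1=O
F11 | step 20 | 8R-hydroxy 6,12-lactone, 3-OTBS | C=C1C(=O)O[C@@H]2/C=C(/C)[C@@H](O[Si](C)(C)C(C)(C)C)C/C=C(/C(=O)OC)C[C@@H](O)[C@@H]12
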